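If reagent crosses between the phases faster than it reacts, says the first of two chemists, this flask is an ordinary bimolecular reaction. Reagent starts in the second phase, crosses into the reaction phase and meets substrate there to give target. Target can decompose, pass into the second phase, crystallise or take up more substrate, and reagent can also form homo dimer.

substrate 0.050 M; reagent in the second phase 0.0475 M; time 10 h; volume of the second phase over the first 1.0

- how much target and product in the second phase and crystals together there is at 10 h, in percent of the substrate charged
- concentration of target in solution at 10 h, in percent of saturation

    reagent in the reaction phase ⇌ reagent in the second phase, rate k1*([reagent in the reaction phase] - [reagent in the second phase]/K1) per volume of the first phase (K1 = 3.1, k1 = 1.4 × 10⁻⁴ /s)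
    substrate + reagent in the reaction phase → target (k2 = 0.0074 /M/s)
    target ⇌ product in the second phase, rate k3*([target] - [product in the second phase]/K3) per volume of the first phase (K3 = 20, k3 = 2.1 × 10⁻⁴ /s)
    target → decomposed product (k4 = 1.2 × 10⁻⁴ /s)
    2 reagent in the reaction phase → homo dimer (k5 = 0.0030 /M/s)
    substrate + target → side product (k6 = 0.0011 /M/s)
    crystals ⇌ target, rate k7*(cs7 - [target]) while solid is left; crystals form when [target] > cs7 (cs7 = 0.58 mM, k7 = 0.0057 /s)

The first chemist spreads the reagent charge over equal volumes by the partition ratio 3.1, which puts 0.0116 M in the reaction phase. Held there, it gives substrate a pseudo-first-order half-life of 2.25 h, shorter than the run, so the yield should climb toward the ceiling of 95.0%.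

I hold the other view. A reagent in the reaction phase can react with substrate, at a first-order rate of 0.0074 /M/s times [substrate], or cross back, at 1.4 × 10⁻⁴ /s. The quantity to carry is the crossing concentration, the [substrate] at which these two rates are equal: 0.0189 M. Above it, reaction outruns return, and this flask is charged above it, but by a factor of 2.64, so I call neither reaction nor transfer the rate-limiting step.

The share of reagent that reacts is 0.725 at the charge and half at the crossing. Substrate falls as it reacts, so the share falls from its first figure. I take the crossing's share for the run, a low figure, which leaves room for the reagent going to homo dimer, a loss I do not reckon. Reagent delivered to substrate in the run is then 0.0264 M. That leaves [substrate] at 0.0236 M, still above the crossing, so the figure I took is indeed on the low side.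

That makes target at 7.34 × 10⁻⁷ M/s on average, faster than decomposition at the solubility 0.58 mM, which is 6.96 × 10⁻⁸ M/s. So crystals should form and dissolved target should stay slightly above solubility. Decomposition then costs 0.00251 M, and my yield is 47.8%.

The forecast takes the same side: “Reagent leaks slowly out of the second phase”. It gives 45% and 107%, its yield a little below mine.

The simulation gives 46.1% and 107%, so the forecast held.

Substrate at 10.0 h stands at 0.0224 M, still above the crossing. The first chemist's balance belongs far below the crossing, where return outruns reaction. The neighbour charged with 0.12 M of substrate starts further above it, with a share of 0.864. The same reckoning, with the share taken at the charge, delivers 0.0358 M. Less the same decomposition, that is 27.7% of its larger charge. The simulation of that neighbour gives 23.8%, with 69% of its substrate left.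

The rate constants were chosen freely; the rest is arithmetic.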